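Decide first what you will carry from one flask to the next: percent of J per minute, or turnovers, meaning E made per minute per catalyst charged.

| flask | J | D | Z | temperature | remark | time |
|---|---|---|---|---|---|---|
| dusk | 0.070 M | 0.065 M | 0.50 mM | 58 °C | run made earlier |  |
| winter | 0.11 M | 0.065 M | 0.50 mM | 74 °C | run made earlier |  |
| Sunday's | 0.050 M | 0.0650 M | 0.50 mM | 80 °C |  | 30 min |
| Wednesday's | 0.050 M | 0.0650 M | 0.50 mM |  | at 50 °C until 6.0 min, from then on at 80 °C | 30 min |
| Tuesday's | 0.050 M | 0.0650 M | 0.50 mM | 50 °C |  | 30 min |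

| run | time / min | E / % | J / % |
|---|---|---|---|
| dusk | 8.00 | 0.3 | 99.3 |
| dusk | 12.0 | 0 | 99.5 |
| dusk | 20.0 | 1.4 | 98.6 |
| dusk | 30.0 | 1.2 | 97.9 |
| dusk | 60.0 | 2.4 | 96.8 |
| dusk | 80.0 | 3.2 | 95.3 |
| winter | 2.50 | 0.2 | 99.0 |
| winter | 4.00 | 0.4 | 98.7 |
| winter | 6.00 | 0.9 | 98.9 |
| winter | 10.0 | 0.7 | 97.8 |
| winter | 20.0 | 2.8 | 97.0 |
| winter | 30.0 | 4.4 | 94.7 |

(scatter of a reading: 0.3 percentage points)

- the flask that comes out highest in amount of E, in percent of the J charged, or "all alike" when all lie within 1.5 percentage points (Sunday's / Wednesday's / Tuesday's / all alike)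
- E at the end, in percent of the J charged, Sunday's
- E at the end, in percent of the J charged, Wednesday's
- E at the end, in percent of the J charged, Tuesday's

The bench habit is percent per minute and a doubling every 10 degrees. By its last reading the dusk run made 3.2 % in 80.0 min and the winter run 4.4 % in 30.0 min, each reading good to 0.3 percentage points. So percent per minute rose 3.67 times from 58 °C to 74 °C, which is 1.88 doublings, and you might let that pass. But a percent is counted on the J charge, and the winter charge stands 1.57 times over the dusk charge and 2.20 times over the charge of the new flasks. That ratio is the border of the rule: percent carries across charges if the rate follows J, and the two runs can't show it, because J and temperature rose together.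

So take the opposite case as the zero of the scale. J per Z stood at 140 and 220 and stands at 100 in the new flasks, and I commit to a catalyst that turns at its own pace whatever the J (zero order in J). The last readings then give a turnover rate of 0.0560 min⁻¹ in the dusk run and 0.323 min⁻¹ in the winter run, a factor of 5.76. Carrying that factor on evenly in temperature gives the hot turnover rate, 0.622 min⁻¹ at 80 °C, and 0.0233 min⁻¹ at 50 °C. My reckoning is therefore 18.7 % for Sunday's, 15.1 % for Wednesday's and 0.700 % for Tuesday's.

The forecast has 6.5 %, 5.3 % and 0.6 %, the first and last being what rates doubled every 10 degrees from the dusk run give: “Sunday's comes out highest, narrowly ahead of Wednesday's”.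

The flasks give 16.9 % for Sunday's, 13.8 % for Wednesday's and 0.582 % for Tuesday's.

    D + Z ⇌ G (K = 17.1 L mol⁻¹, k = 53.9 L mol⁻¹ min⁻¹, Ea = 39.0 kJ mol⁻¹, ΔH = −1.00 kJ mol⁻¹)
    J + G → L (k = 2220 L mol⁻¹ min⁻¹, Ea = 48.0 kJ mol⁻¹)
    L → Q + X (k = 3.89 min⁻¹, Ea = 90.0 kJ mol⁻¹)
    X → Z + E (k = 0.860 min⁻¹, Ea = 110 kJ mol⁻¹)
    (constants at 80 °C)

At 30.0 min in Sunday's flask, X holds 65.6 % of the catalyst, the resting state. That flask's own turnover rate, averaged over its 30 min, comes to 0.564 min⁻¹, against the 0.622 min⁻¹ carried. Put 0.622 min⁻¹ on a flask like Wednesday's with 0.0020 M of Z, for its hot 24.0 min, and you reckon 59.7 %; that flask gives 52.9 %.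

The readings stem from a simulated flask from invented constants, noise included.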